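**Retrosynthetic overview**
1. Feature: the target is an open-chain C16 3,5-dione (C1 benzylic, C16 the terminal methyl). The guaiacol ring carbon para to the OH is bonded to C1, two carbons from the C3 carbonyl, and this aryl–C1H2–C2H2–C3(=O) unit carries the plan; there is no stereocentre and no ring besides the arene.
2. C3–C4 disconnection (aldol, made first): 2-tridecanone 1, through its methyl-side lithium enolate 3, plus acrolein 2, by way of lithium aldolate 4, to racemic 3-hydroxyhexadec-1-en-5-one 5.
3. Aryl–C1 disconnection (made last): 5 plus 4-iodo-2-methoxyphenol 6 by Heck arylation in which the C3 carbinol becomes the C3 ketone as the bond forms, through enol 7, to [12]-gingerdione 8.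
4. Rings: none is formed; the aromatic ring enters intact with 6.

Key step: step 2

Remark: 8 is drawn in the diketo form of the target SMILES (in solution it should sit largely as the hydrogen-bonded C3/C5 enol, the same compound), and palladium-bound states of the catalytic cycle in step 2 are treated as catalyst states and carry no numbers.

**Step 1**
Reactants: 1 2-tridecanone; 2 acrolein
Product: 5 racemic 3-hydroxyhexadec-1-en-5-one, via lithium tridec-1-en-2-olate 3 (not isolated), via lithium 5-oxohexadec-1-en-3-olate 4 (not isolated)
Conditions: LiN(iPr)2 (commercial solution, 1.05 equiv), THF, −78 °C, 1 added dropwise; 2 (1.2 equiv, freshly distilled), −78 °C, short contact; AcOH (1.2 equiv) in THF at −78 °C, then warm and extract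
Reagents that add atoms: none
Why: Directed (crossed) aldol addition, in which the hindered amide base should remove the less hindered methyl proton of 1 irreversibly at −78 °C to give kinetic enolate 3, which adds through a closed six-membered lithium-bridged transition state to the carbonyl carbon of 2 (1,2- in preference to 1,4-addition at low temperature), the new C3 carbinol centre forming racemic, which is immaterial because C3 becomes a carbonyl carbon in step 2, while the cold acetic acid quench of aldolate 4 forestalls retro-aldol cleavage and dehydration.

**Step 2**
Reactants: 5 racemic 3-hydroxyhexadec-1-en-5-one (1.2 equiv); 6 4-iodo-2-methoxyphenol (1.0 equiv)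
Product: 8 [12]-gingerdione (1-(4-hydroxy-3-methoxyphenyl)hexadecane-3,5-dione), via C2-C3 enol 7 (not isolated)
Conditions: Pd(OAc)2 (5 mol %), Bu4NCl (1.0 equiv), NaHCO3 (2.5 equiv), degassed DMF, N2, 45–50 °C; dilute aqueous citric acid work-up
Reagents that add atoms: none
Why: Pd(OAc)2 is reduced in the flask to zerovalent palladium, held in solution as chloride-ligated species by Bu4NCl, which adds oxidatively to the C–I bond of 6; syn carbopalladation of the terminal alkene of 5 puts the aryl group on C1 and palladium on C2, syn β-hydride elimination of the C3–H releases enol 7, which tautomerises to the C3 ketone of 8, and NaHCO3 takes up HI from the palladium hydride to return zerovalent palladium. The closest known reaction type is the Heck arylation of secondary allylic alcohols to β-aryl ketones under ligand-free phase-transfer (Jeffery) conditions, as in the arylation of but-3-en-2-ol by iodophenols to 4-arylbutan-2-ones. No ring is closed and no stereocentre is created; the racemic C3 carbinol centre of 5 is erased as C3 becomes sp2. Aryl delivery to C1 is needed, and the monosubstituted, electronically unbiased alkene should secure it because the aryl group migrates to the unhindered terminal carbon. Hydride loss from C3 and not from benzylic C1 is needed: the C3–H is activated by the geminal oxygen and its loss is made irreversible by enol-to-ketone tautomerisation, whereas elimination toward C1 leaves a palladium hydride–alkene complex that can re-insert and return. Bicarbonate at 45–50 °C is too weak a base to ionise the guaiacol OH appreciably, to drive retro-aldol or E1cB dehydration of the β-hydroxy ketone, or to bring about α-arylation of the product dione, so the phenol, the C5 ketone and the product should survive.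

**Compound list**
1 | 2-tridecanone (tridecan-2-one) | CCCCCCCCCCCC(C)=O | starting material
2 | acrolein (prop-2-enal) | C=CC=O | starting material
3 | lithium tridec-1-en-2-olate (kinetic methyl-side enolate of 1, not isolated) | [Li+].C=C([O-])CCCCCCCCCCC | intermediate
4 | lithium 5-oxohexadec-1-en-3-olate (racemic lithium aldolate, not isolated) | [Li+].C=CC([O-])CC(=O)CCCCCCCCCCC | intermediate
5 | racemic 3-hydroxyhexadec-1-en-5-one | C=CC(O)CC(=O)CCCCCCCCCCC | intermediate
6 | 4-iodo-2-methoxyphenol | COc1cc(I)ccc1O | starting material
7 | 3-hydroxy-1-(4-hydroxy-3-methoxyphenyl)hexadec-2-en-5-one (C2=C3 enol, double-bond geometry undefined, not isolated) | CCCCCCCCCCCC(=O)CC(O)=CCc1ccc(O)c(OC)c1 | intermediate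
8 | [12]-gingerdione, 1-(4-hydroxy-3-methoxyphenyl)hexadecane-3,5-dione | CCCCCCCCCCCC(=O)CC(=O)CCc1ccc(O)c(OC)c1 | target

**Total step count:** 2
**Longest linear sequence:** 2 steps (1 → 5 → 8)

**Steps most likely to fail** (the route has only two steps, so both are ranked, the riskier first)

Step 2. Several processes may compete with the coupling:
- loss of water or retro-aldol cleavage of the β-hydroxy ketone under warm bicarbonate before it couples;
- isomerisation of 5 by the palladium hydride to the saturated dione without arylation;
- β-hydride elimination toward benzylic C1, leaving the carbinol unoxidised;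
- binding of palladium by the product dione or the phenol, which would stall turnover.

The fallback sets out from 1 and comes back to the route at 8; it gives up the palladium step and makes the C1–C2 bond instead. Compound 1 would be acylated at its methyl group by ethyl acetate under NaH in THF (Claisen condensation) to give, after acidification, pentadecane-2,4-dione F1. F1 would be deprotonated twice by LiN(iPr)2 (2.2 equiv, THF, −78 to 0 °C) to dilithium pentadeca-1,3-diene-2,4-diolate F2. F2 should be alkylated only at its more basic terminal CH2 carbon by purchased 4-(benzyloxy)-3-methoxybenzyl chloride, so that the C2-versus-C4 question does not arise, to give after a dilute HCl quench 1-[4-(benzyloxy)-3-methoxyphenyl]hexadecane-3,5-dione F3. Hydrogenolysis of the benzyl ether (H2, 10 % Pd on carbon, EtOAc, room temperature) would then give 8.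

Step 1. Three processes may lower the outcome:
- incomplete regiocontrol of enolisation, some internal enolate leading to the branched aldol;
- base-induced polymerisation of, or conjugate addition to, acrolein;
- retro-aldol cleavage or dehydration during quench and chromatography.

The fallback sets out from 2 and comes back to the route at 5; it builds the C5 ketone after the C3–C4 bond from a nucleophile with a single enolisable position. N-Methoxy-N-methylacetamide would be converted by LiN(iPr)2 in THF at −78 °C into lithium 1-[methoxy(methyl)amino]ethen-1-olate F4. F4 adds 1,2 to 2 and, after an acetic acid quench, should give racemic 3-hydroxy-N-methoxy-N-methylpent-4-enamide F5. Treatment of F5 with C11H23MgBr (3 equiv, THF, 0 °C; the first equivalent takes the OH proton) and aqueous NH4Cl work-up would give 5 by Weinreb ketone synthesis, the ketone being unveiled only on work-up.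

**Further compounds**
F1 | step 2 | pentadecane-2,4-dione | CCCCCCCCCCCC(=O)CC(C)=O
F2 | step 2 | dilithium pentadeca-1,3-diene-2,4-diolate | [Li+].[Li+].C=C([O-])C=C([O-])CCCCCCCCCCC
F3 | step 2 | 1-[4-(benzyloxy)-3-methoxyphenyl]hexadecane-3,5-dione | CCCCCCCCCCCC(=O)CC(=O)CCc1ccc(OCc2ccccc2)c(OC)c1
F4 | step 1 | lithium 1-[methoxy(methyl)amino]ethen-1-olate | [Li+].C=C([O-])N(C)OC
F5 | step 1 | racemic 3-hydroxy-N-methoxy-N-methylpent-4-enamide | C=CC(O)CC(=O)N(C)OC
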